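**Retrosynthetic overview**

Numbering: ring C1 (CMe2), C2, C3 (C=O), C4, C5 (C(Me)OH), C6 (CH), chain C7–C15; primes mark the (5'R,6'S) half. The chain is cut at C11=C12 and C11'=C12' (two Wittig reactions of C15 phosphonium salts with the C10 trienedial) and at C8–C9/C7=C8 (Pd coupling of a ring–C7H2–C8H=N–NHTs hydrazone with an alkenyl iodide).
The (5'R,6'S) ring is opened at C4–C5 (aldol) and re-closed at C2–C5: its C5, C6, C1 and C2 are the four-membered ring of a 2-acetylcyclobutan-1-ol, so the ring arises by a two-atom expansion (retro-aldol, then aldol of the acetyl carbons C3/C4).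
Enabling feature: the β-hydroxy ketone C3(=O)–C4–C5(OH), flanked by gem-dimethyl C1 and the C6–H stereocentre, is the retro-aldol/aldol isomer of the cyclobutanone ring of chrysanthenone, the photoisomer of (1S,5S)-verbenone (C=O → C5, CMe2 → C1, bridgeheads → C6 and C2, the C(Me)=CH–CH2 bridge → C3 with C4 as its methyl, C8 and C7 after ozonolysis).
Ring order: the (5'R,6'S) ring is formed in step 3; the (5S,6S) ring is the same ring after inversion at C5 through enone, epoxide and reductive opening (steps 9–11); no other ring is built.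

Key step: step 3

Remark: (1S,5S)-verbenone of high enantiomeric purity is assumed (material of low ee would first be made from enantiopure (−)-α-pinene by allylic oxidation), and ethyl (E)-3-iodobut-2-enoate is taken as a purchasable building block. All polyene steps are run under argon in dim light.

**Route**

Step 1
Reactants: 1 (1S,5S)-(−)-verbenone
Product: 2 (1R,5S)-chrysanthenone
Conditions: hν (medium-pressure Hg lamp, Pyrex filter), cyclohexane, rt, stopped at partial conversion
Reagents that add atoms: none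
Why: The known photochemical 1,3-alkyl shift of verbenone moves the gem-dimethyl bridge carbon to the enone β-carbon and should give the bridged cyclobutanone; the bridgehead next to the carbonyl (later C6) is not touched and keeps its configuration, and the new bridgehead is fixed by the bicyclic frame.

Step 2
Reactants: 2 (1R,5S)-chrysanthenone
Product: 3 (1R,5S,6R)-2,6,7,7-tetramethylbicyclo[3.1.1]hept-2-en-6-ol
Conditions: MeLi (1.2 equiv), THF, −78 °C; aq. NH4Cl at −78 °C
Reagents that add atoms: methyllithium [Li]C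
Why: 1,2-Addition of methyllithium to the strained cyclobutanone, which cannot enolise (bridgehead α-carbons); attack from the face away from the gem-dimethyl bridge is expected, but the carbinol configuration is erased in step 3, so either epimer serves.

Step 3
Reactants: 3 (1R,5S,6R)-2,6,7,7-tetramethylbicyclo[3.1.1]hept-2-en-6-ol
Product: 8 (3R,4S)-4-(2,2-dimethoxyethyl)-3-hydroxy-3,5,5-trimethylcyclohexan-1-one, via cyclobutanol keto aldehyde 4 (not isolated), via cyclobutanol keto acetal 5 (not isolated), via open-chain diketone 6 (not isolated), via pyrrolidine enamine 7 (not isolated)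
Conditions: O3, CH2Cl2/MeOH (4:1), −78 °C; Me2S, −78 to 0 °C; HC(OMe)3, CeCl3·7H2O (10 mol %), 0 °C; then pyrrolidine (0.3 equiv), AcOH (0.3 equiv), 0 °C to rt
Reagents that add atoms: ozone [O-][O+]=O; trimethyl orthoformate COC(OC)OC
Why: Ozonolysis cuts the C(Me)=CH bond of the three-carbon bridge and unveils the 2-acetylcyclobutan-1-ol 4, whose aldehyde is masked at once as the dimethyl acetal 5 (lanthanide-catalysed Luche acetalisation, selective for aldehydes over ketones); the strained β-hydroxy ketone then undergoes retro-aldol cleavage of the C5–C2 ring bond to the 1,5-diketone 6, and pyrrolidine converts the unhindered C3 methyl ketone into its terminal enamine 7, which adds to the C5 ketone. The closest known reaction types are the de Mayo retro-aldol/aldol sequence of 2-acylcyclobutanols and the Hajos–Parrish-type enamine aldol cyclisation of 1,5-diketones. The six-membered ring closes in the 6-(enolexo)-exo-trig mode, so the cyclobutane C5–C6–C1–C2 is expanded by the two acetyl carbons C3 and C4. C6 is the old verbenone C1 and should keep its configuration because only the C3 ketone is activated and the hindered C5 ketone is not enolised under the buffered amine catalyst; C5 is set in a chair transition state with the C6 side chain and the C5 methyl equatorial (an axial C5 methyl would be syn-diaxial to the axial C1 methyl), which puts the hydroxyl cis to the side chain, and the reversible aldol lets the C5 epimer return to this product. The step needs regioselection between the two methyl ketones, secured by the steric bias of enamine formation (C3 ketone next to a CH2 versus the α-branched C5 ketone), and it must be stopped before dehydration, which the low temperature should secure.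

Step 4
Reactants: 8 (3R,4S)-4-(2,2-dimethoxyethyl)-3-hydroxy-3,5,5-trimethylcyclohexan-1-one
Product: 9 (1R,2S)-2-(2,2-dimethoxyethyl)-5,5-dimethoxy-1,3,3-trimethylcyclohexan-1-ol
Conditions: HC(OMe)3, MeOH, PPTS (cat.), rt; Et3N quench
Reagents that add atoms: trimethyl orthoformate COC(OC)OC
Why: Acid-catalysed ketalisation of the unhindered cyclohexanone with the orthoformate as water scavenger; with C3 masked the β-hydroxy ketone can no longer undergo retro-aldol cleavage or elimination in the basic steps that follow.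

Step 5
Reactants: 9 (1R,2S)-2-(2,2-dimethoxyethyl)-5,5-dimethoxy-1,3,3-trimethylcyclohexan-1-ol
Product: 10 2-[(1S,6R)-4,4-dimethoxy-2,2,6-trimethyl-6-(triethylsilyloxy)cyclohexyl]acetaldehyde
Conditions: Et3SiOTf (3 equiv), 2,6-lutidine (4 equiv), CH2Cl2, 0 °C; then H2O
Reagents that add atoms: triethylsilyl triflate CC[Si](CC)(CC)OS(=O)(=O)C(F)(F)F; water O
Why: The silyl triflate/2,6-lutidine acetal cleavage is known to unmask acetals of aldehydes while ketals of ketones stay intact, and the same reagent silylates the tertiary alcohol in the same operation.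

Step 6
Reactants: 10 2-[(1S,6R)-4,4-dimethoxy-2,2,6-trimethyl-6-(triethylsilyloxy)cyclohexyl]acetaldehyde; 11 ethyl (E)-3-iodobut-2-enoate
Product: 13 ethyl (2E,4E)-5-[(1S,6R)-4,4-dimethoxy-2,2,6-trimethyl-6-(triethylsilyloxy)cyclohexyl]-3-methylpenta-2,4-dienoate, via tosylhydrazone 12 (not isolated)
Conditions: TsNHNH2, 1,4-dioxane, rt; then 11, Pd2(dba)3 (2.5 mol %), XPhos (10 mol %), LiOtBu (2.4 equiv), 90 °C
Reagents that add atoms: none
Why: Barluenga coupling (palladium-catalysed cross-coupling of an aldehyde N-tosylhydrazone with an alkenyl halide): the palladium carbene at C8 takes up the alkenyl group by migratory insertion (C8–C9 bond) and β-hydride elimination towards C7, the only β-hydrogens available, should give the (7E)-alkene of the conjugated dienoate without touching C6.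

Step 7
Reactants: 13 ethyl (2E,4E)-5-[(1S,6R)-4,4-dimethoxy-2,2,6-trimethyl-6-(triethylsilyloxy)cyclohexyl]-3-methylpenta-2,4-dienoate
Product: 14 (2E,4E)-5-[(1S,6R)-4,4-dimethoxy-2,2,6-trimethyl-6-(triethylsilyloxy)cyclohexyl]-3-methylpenta-2,4-dien-1-ol
Conditions: i-Bu2AlH (2.5 equiv), CH2Cl2, −78 °C; aq. potassium sodium tartrate
Reagents that add atoms: none
Why: 1,2-Reduction of the dienoate to the primary allylic alcohol by the aluminium hydride; ketal and silyl ether are inert.

Step 8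
Reactants: 14 (2E,4E)-5-[(1S,6R)-4,4-dimethoxy-2,2,6-trimethyl-6-(triethylsilyloxy)cyclohexyl]-3-methylpenta-2,4-dien-1-ol
Product: 16 [(2E,4E)-5-[(1S,6R)-4,4-dimethoxy-2,2,6-trimethyl-6-(triethylsilyloxy)cyclohexyl]-3-methylpenta-2,4-dien-1-yl]triphenylphosphonium bromide, via allylic bromide 15 (not isolated)
Conditions: CBr4, PPh3, 2,6-lutidine, CH2Cl2, −20 °C; then PPh3, MeCN, rt
Reagents that add atoms: carbon tetrabromide BrC(Br)(Br)Br; triphenylphosphine c1ccc(cc1)P(c1ccccc1)c1ccccc1
Why: Appel bromination of the primary allylic alcohol followed by SN2 quaternisation of triphenylphosphine; the neutral conditions spare the dimethyl ketal and the silyl ether.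

Step 9
Reactants: 8 (3R,4S)-4-(2,2-dimethoxyethyl)-3-hydroxy-3,5,5-trimethylcyclohexan-1-one
Product: 18 (4S)-4-(2,2-dimethoxyethyl)-3,5,5-trimethylcyclohex-2-en-1-one, via tertiary trifluoroacetate 17 (not isolated)
Conditions: (CF3CO)2O, Et3N, DMAP (cat.), CH2Cl2, 0 °C; then DBU, rt
Reagents that add atoms: none
Why: Acylation of the tertiary alcohol and E1cB elimination through the C4 enolate should give the conjugated enone; C6 is a γ-position and is not deprotonated, so its configuration is kept.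

Step 10
Reactants: 18 (4S)-4-(2,2-dimethoxyethyl)-3,5,5-trimethylcyclohex-2-en-1-one
Product: 19 (1R,5S,6R)-5-(2,2-dimethoxyethyl)-4,4,6-trimethyl-7-oxabicyclo[4.1.0]heptan-2-one
Conditions: H2O2 (30% aq.), NaOH (cat.), MeOH, 0 °C
Reagents that add atoms: hydrogen peroxide OO
Why: Weitz–Scheffer nucleophilic epoxidation as known for isophorone; hydroperoxide should add axially to C5 on the face opposite to the C6 side chain, so that the epoxide oxygen is trans to the side chain.

Step 11
Reactants: 19 (1R,5S,6R)-5-(2,2-dimethoxyethyl)-4,4,6-trimethyl-7-oxabicyclo[4.1.0]heptan-2-one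
Product: 20 (3S,4S)-4-(2,2-dimethoxyethyl)-3-hydroxy-3,5,5-trimethylcyclohexan-1-one
Conditions: SmI2 (2.2 equiv), THF/MeOH, −90 °C
Reagents that add atoms: none
Why: Reductive cleavage of the Cα–O bond of the α,β-epoxy ketone by samarium diiodide leaves the C5–O bond untouched, so the tertiary alcohol keeps the epoxide configuration (hydroxyl trans to the side chain) and no elimination should occur at this temperature.

Step 12
Reactants: 20 (3S,4S)-4-(2,2-dimethoxyethyl)-3-hydroxy-3,5,5-trimethylcyclohexan-1-one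
Product: 21 (1S,2S)-2-(2,2-dimethoxyethyl)-5,5-dimethoxy-1,3,3-trimethylcyclohexan-1-ol
Conditions: HC(OMe)3, MeOH, PPTS (cat.), rt; Et3N quench
Reagents that add atoms: trimethyl orthoformate COC(OC)OC
Why: Acid-catalysed ketalisation as in step 4; the fast ketalisation at room temperature should outrun any acid-catalysed retro-aldol epimerisation at C5.

Step 13
Reactants: 21 (1S,2S)-2-(2,2-dimethoxyethyl)-5,5-dimethoxy-1,3,3-trimethylcyclohexan-1-ol
Product: 22 2-[(1S,6S)-4,4-dimethoxy-2,2,6-trimethyl-6-(triethylsilyloxy)cyclohexyl]acetaldehyde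
Conditions: Et3SiOTf (3 equiv), 2,6-lutidine (4 equiv), CH2Cl2, 0 °C; then H2O
Reagents that add atoms: triethylsilyl triflate CC[Si](CC)(CC)OS(=O)(=O)C(F)(F)F; water O
Why: Chemoselective silyl triflate/2,6-lutidine cleavage of the aldehyde acetal with silylation of the tertiary alcohol, as in step 5.

Step 14
Reactants: 22 2-[(1S,6S)-4,4-dimethoxy-2,2,6-trimethyl-6-(triethylsilyloxy)cyclohexyl]acetaldehyde; 11 ethyl (E)-3-iodobut-2-enoate
Product: 24 ethyl (2E,4E)-5-[(1S,6S)-4,4-dimethoxy-2,2,6-trimethyl-6-(triethylsilyloxy)cyclohexyl]-3-methylpenta-2,4-dienoate, via tosylhydrazone 23 (not isolated)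
Conditions: TsNHNH2, 1,4-dioxane, rt; then 11, Pd2(dba)3 (2.5 mol %), XPhos (10 mol %), LiOtBu (2.4 equiv), 90 °C
Reagents that add atoms: none
Why: Barluenga coupling as in step 6, forming C8–C9 and the (7E)-alkene.

Step 15
Reactants: 24 ethyl (2E,4E)-5-[(1S,6S)-4,4-dimethoxy-2,2,6-trimethyl-6-(triethylsilyloxy)cyclohexyl]-3-methylpenta-2,4-dienoate
Product: 25 (2E,4E)-5-[(1S,6S)-4,4-dimethoxy-2,2,6-trimethyl-6-(triethylsilyloxy)cyclohexyl]-3-methylpenta-2,4-dien-1-ol
Conditions: i-Bu2AlH (2.5 equiv), CH2Cl2, −78 °C; aq. potassium sodium tartrate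
Reagents that add atoms: none
Why: 1,2-Reduction of the dienoate to the allylic alcohol, as in step 7.

Step 16
Reactants: 25 (2E,4E)-5-[(1S,6S)-4,4-dimethoxy-2,2,6-trimethyl-6-(triethylsilyloxy)cyclohexyl]-3-methylpenta-2,4-dien-1-ol
Product: 27 [(2E,4E)-5-[(1S,6S)-4,4-dimethoxy-2,2,6-trimethyl-6-(triethylsilyloxy)cyclohexyl]-3-methylpenta-2,4-dien-1-yl]triphenylphosphonium bromide, via allylic bromide 26 (not isolated)
Conditions: CBr4, PPh3, 2,6-lutidine, CH2Cl2, −20 °C; then PPh3, MeCN, rt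
Reagents that add atoms: carbon tetrabromide BrC(Br)(Br)Br; triphenylphosphine c1ccc(cc1)P(c1ccccc1)c1ccccc1
Why: Appel bromination and phosphine quaternisation, as in step 8.

Step 17
Reactants: 16 [(2E,4E)-5-[(1S,6R)-4,4-dimethoxy-2,2,6-trimethyl-6-(triethylsilyloxy)cyclohexyl]-3-methylpenta-2,4-dien-1-yl]triphenylphosphonium bromide; 28 (2E,4E,6E)-2,7-dimethylocta-2,4,6-trienedial
Product: 30 (2E,4E,6E,8E,10E,12E)-13-[(1S,6R)-4,4-dimethoxy-2,2,6-trimethyl-6-(triethylsilyloxy)cyclohexyl]-2,7,11-trimethyltrideca-2,4,6,8,10,12-hexaenal, via phosphorus ylide 29 (not isolated)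
Conditions: 28 (3 equiv), NaOMe (1.1 equiv), CH2Cl2/MeOH, 0 °C, slow addition of 16
Reagents that add atoms: none
Why: Wittig olefination of the C15 allylic ylide with an excess of the symmetrical C10 dialdehyde should stop at the mono-adduct (C11'=C12' bond), as in established C15 + C10 carotenoid practice; any Z isomer at the new bond is corrected after step 18.

Step 18
Reactants: 27 [(2E,4E)-5-[(1S,6S)-4,4-dimethoxy-2,2,6-trimethyl-6-(triethylsilyloxy)cyclohexyl]-3-methylpenta-2,4-dien-1-yl]triphenylphosphonium bromide; 30 (2E,4E,6E,8E,10E,12E)-13-[(1S,6R)-4,4-dimethoxy-2,2,6-trimethyl-6-(triethylsilyloxy)cyclohexyl]-2,7,11-trimethyltrideca-2,4,6,8,10,12-hexaenal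
Product: 32 (all-E)-(5S,6S,5'R,6'S)-3,3,3',3'-tetramethoxy-5,5'-bis(triethylsilyloxy)-5,6,5',6'-tetrahydro-β,β-carotene, via phosphorus ylide 31 (not isolated)
Conditions: NaOMe (1.1 equiv), CH2Cl2/MeOH, 0 °C to rt; then n-heptane, reflux (Z to E isomerisation)
Reagents that add atoms: none
Why: The second Wittig olefination (C11=C12 bond) completes the C40 chain with the two different end groups, and the usual thermal isomerisation of carotenoid Z isomers should give the all-E polyene.

Step 19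
Reactants: 32 (all-E)-(5S,6S,5'R,6'S)-3,3,3',3'-tetramethoxy-5,5'-bis(triethylsilyloxy)-5,6,5',6'-tetrahydro-β,β-carotene
Product: 34 (all-E)-(5S,6S,5'R,6'S)-5,5'-dihydroxy-5,6,5',6'-tetrahydro-β,β-carotene-3,3'-dione, via diol bis-ketal 33 (not isolated)
Conditions: Bu4NF, THF, 0 °C to rt; then PPTS (cat.), acetone/H2O (10:1), rt
Reagents that add atoms: water O
Why: Fluoride removes both silyl ethers while the ketones are still masked (no retro-aldol possible), and mild acid hydrolysis of the two dimethyl ketals then frees the β-hydroxy ketones without dehydration or epimerisation at C5.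

**Compound list**

1 | (1S,5S)-(−)-verbenone, (1S,5S)-4,6,6-trimethylbicyclo[3.1.1]hept-3-en-2-one | CC1=CC(=O)[C@H]2C[C@@H]1C2(C)C | starting material
2 | (1R,5S)-chrysanthenone, (1R,5S)-2,7,7-trimethylbicyclo[3.1.1]hept-2-en-6-one | CC1=CC[C@@H]2C(=O)[C@H]1C2(C)C | intermediate
3 | (1R,5S,6R)-2,6,7,7-tetramethylbicyclo[3.1.1]hept-2-en-6-ol | CC1=CC[C@@H]2[C@@](C)(O)[C@H]1C2(C)C | intermediate
4 | 2-[(1S,2R,3R)-3-acetyl-2-hydroxy-2,4,4-trimethylcyclobutyl]acetaldehyde | O=CC[C@@H]1[C@@](C)(O)[C@H](C(C)=O)C1(C)C | intermediate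
5 | 1-[(1R,2R,3S)-3-(2,2-dimethoxyethyl)-2-hydroxy-2,4,4-trimethylcyclobutyl]ethan-1-one | COC(OC)C[C@@H]1[C@@](C)(O)[C@H](C(C)=O)C1(C)C | intermediate
6 | (3S)-3-(2,2-dimethoxyethyl)-4,4-dimethylheptane-2,6-dione | COC(OC)C[C@H](C(C)=O)C(C)(C)CC(C)=O | intermediate
7 | (3S)-3-(2,2-dimethoxyethyl)-4,4-dimethyl-6-(pyrrolidin-1-yl)hept-6-en-2-one | COC(OC)C[C@H](C(C)=O)C(C)(C)CC(=C)N1CCCC1 | intermediate
8 | (3R,4S)-4-(2,2-dimethoxyethyl)-3-hydroxy-3,5,5-trimethylcyclohexan-1-one (hydroxyl cis to the side chain) | COC(OC)C[C@H]1C(C)(C)CC(=O)C[C@@]1(C)O | intermediate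
9 | (1R,2S)-2-(2,2-dimethoxyethyl)-5,5-dimethoxy-1,3,3-trimethylcyclohexan-1-ol | COC(OC)C[C@H]1C(C)(C)CC(OC)(OC)C[C@@]1(C)O | intermediate
10 | 2-[(1S,6R)-4,4-dimethoxy-2,2,6-trimethyl-6-(triethylsilyloxy)cyclohexyl]acetaldehyde | O=CC[C@H]1C(C)(C)CC(OC)(OC)C[C@@]1(C)O[Si](CC)(CC)CC | intermediate
11 | ethyl (E)-3-iodobut-2-enoate | CCOC(=O)/C=C(C)/I | starting material
12 | N-tosylhydrazone of aldehyde 10 | Cc1ccc(cc1)S(=O)(=O)N/N=C/C[C@H]1C(C)(C)CC(OC)(OC)C[C@@]1(C)O[Si](CC)(CC)CC | intermediate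
13 | ethyl (2E,4E)-5-[(1S,6R)-4,4-dimethoxy-2,2,6-trimethyl-6-(triethylsilyloxy)cyclohexyl]-3-methylpenta-2,4-dienoate | CCOC(=O)/C=C(C)/C=C/[C@H]1C(C)(C)CC(OC)(OC)C[C@@]1(C)O[Si](CC)(CC)CC | intermediate
14 | (2E,4E)-5-[(1S,6R)-4,4-dimethoxy-2,2,6-trimethyl-6-(triethylsilyloxy)cyclohexyl]-3-methylpenta-2,4-dien-1-ol | OC/C=C(C)/C=C/[C@H]1C(C)(C)CC(OC)(OC)C[C@@]1(C)O[Si](CC)(CC)CC | intermediate
15 | allylic bromide of 14 (CH2Br in place of CH2OH; 2E,4E) | BrC/C=C(C)/C=C/[C@H]1C(C)(C)CC(OC)(OC)C[C@@]1(C)O[Si](CC)(CC)CC | intermediate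
16 | [(2E,4E)-5-[(1S,6R)-4,4-dimethoxy-2,2,6-trimethyl-6-(triethylsilyloxy)cyclohexyl]-3-methylpenta-2,4-dien-1-yl]triphenylphosphonium bromide | c1ccccc1[P+](c1ccccc1)(c1ccccc1)C/C=C(C)/C=C/[C@H]1C(C)(C)CC(OC)(OC)C[C@@]1(C)O[Si](CC)(CC)CC.[Br-] | intermediate
17 | tertiary trifluoroacetate of 8 | COC(OC)C[C@H]1C(C)(C)CC(=O)C[C@@]1(C)OC(=O)C(F)(F)F | intermediate
18 | (4S)-4-(2,2-dimethoxyethyl)-3,5,5-trimethylcyclohex-2-en-1-one | COC(OC)C[C@H]1C(C)(C)CC(=O)C=C1C | intermediate
19 | (1R,5S,6R)-5-(2,2-dimethoxyethyl)-4,4,6-trimethyl-7-oxabicyclo[4.1.0]heptan-2-one (epoxide oxygen trans to the side chain) | COC(OC)C[C@H]1C(C)(C)CC(=O)[C@@H]2O[C@]12C | intermediate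
20 | (3S,4S)-4-(2,2-dimethoxyethyl)-3-hydroxy-3,5,5-trimethylcyclohexan-1-one (hydroxyl trans to the side chain) | COC(OC)C[C@H]1C(C)(C)CC(=O)C[C@]1(C)O | intermediate
21 | (1S,2S)-2-(2,2-dimethoxyethyl)-5,5-dimethoxy-1,3,3-trimethylcyclohexan-1-ol | COC(OC)C[C@H]1C(C)(C)CC(OC)(OC)C[C@]1(C)O | intermediate
22 | 2-[(1S,6S)-4,4-dimethoxy-2,2,6-trimethyl-6-(triethylsilyloxy)cyclohexyl]acetaldehyde | O=CC[C@H]1C(C)(C)CC(OC)(OC)C[C@]1(C)O[Si](CC)(CC)CC | intermediate
23 | N-tosylhydrazone of aldehyde 22 | Cc1ccc(cc1)S(=O)(=O)N/N=C/C[C@H]1C(C)(C)CC(OC)(OC)C[C@]1(C)O[Si](CC)(CC)CC | intermediate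
24 | ethyl (2E,4E)-5-[(1S,6S)-4,4-dimethoxy-2,2,6-trimethyl-6-(triethylsilyloxy)cyclohexyl]-3-methylpenta-2,4-dienoate | CCOC(=O)/C=C(C)/C=C/[C@H]1C(C)(C)CC(OC)(OC)C[C@]1(C)O[Si](CC)(CC)CC | intermediate
25 | (2E,4E)-5-[(1S,6S)-4,4-dimethoxy-2,2,6-trimethyl-6-(triethylsilyloxy)cyclohexyl]-3-methylpenta-2,4-dien-1-ol | OC/C=C(C)/C=C/[C@H]1C(C)(C)CC(OC)(OC)C[C@]1(C)O[Si](CC)(CC)CC | intermediate
26 | allylic bromide of 25 (CH2Br in place of CH2OH; 2E,4E) | BrC/C=C(C)/C=C/[C@H]1C(C)(C)CC(OC)(OC)C[C@]1(C)O[Si](CC)(CC)CC | intermediate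
27 | [(2E,4E)-5-[(1S,6S)-4,4-dimethoxy-2,2,6-trimethyl-6-(triethylsilyloxy)cyclohexyl]-3-methylpenta-2,4-dien-1-yl]triphenylphosphonium bromide | c1ccccc1[P+](c1ccccc1)(c1ccccc1)C/C=C(C)/C=C/[C@H]1C(C)(C)CC(OC)(OC)C[C@]1(C)O[Si](CC)(CC)CC.[Br-] | intermediate
28 | (2E,4E,6E)-2,7-dimethylocta-2,4,6-trienedial | O=C/C(C)=C/C=C/C=C(C)/C=O | starting material
29 | triphenylphosphonium ylide of 16 | c1ccccc1P(c1ccccc1)(c1ccccc1)=C/C=C(C)/C=C/[C@H]1C(C)(C)CC(OC)(OC)C[C@@]1(C)O[Si](CC)(CC)CC | intermediate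
30 | (2E,4E,6E,8E,10E,12E)-13-[(1S,6R)-4,4-dimethoxy-2,2,6-trimethyl-6-(triethylsilyloxy)cyclohexyl]-2,7,11-trimethyltrideca-2,4,6,8,10,12-hexaenal | O=C/C(C)=C/C=C/C=C(C)/C=C/C=C(C)/C=C/[C@H]1C(C)(C)CC(OC)(OC)C[C@@]1(C)O[Si](CC)(CC)CC | intermediate
31 | triphenylphosphonium ylide of 27 | c1ccccc1P(c1ccccc1)(c1ccccc1)=C/C=C(C)/C=C/[C@H]1C(C)(C)CC(OC)(OC)C[C@]1(C)O[Si](CC)(CC)CC | intermediate
32 | (all-E)-(5S,6S,5'R,6'S)-3,3,3',3'-tetramethoxy-5,5'-bis(triethylsilyloxy)-5,6,5',6'-tetrahydro-β,β-carotene | CC(/C=C/C=C(C)/C=C/[C@H]1C(C)(C)CC(OC)(OC)C[C@]1(C)O[Si](CC)(CC)CC)=C\C=C\C=C(C)\C=C\C=C(C)\C=C\[C@H]1C(C)(C)CC(OC)(OC)C[C@@]1(C)O[Si](CC)(CC)CC | intermediate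
33 | (all-E)-(5S,6S,5'R,6'S)-3,3,3',3'-tetramethoxy-5,6,5',6'-tetrahydro-β,β-carotene-5,5'-diol | CC(/C=C/C=C(C)/C=C/[C@H]1C(C)(C)CC(OC)(OC)C[C@]1(C)O)=C\C=C\C=C(C)\C=C\C=C(C)\C=C\[C@H]1C(C)(C)CC(OC)(OC)C[C@@]1(C)O | intermediate
34 | (all-E)-(5S,6S,5'R,6'S)-5,5'-dihydroxy-5,6,5',6'-tetrahydro-β,β-carotene-3,3'-dione | CC(/C=C/C=C(C)/C=C/[C@H]1C(C)(C)CC(=O)C[C@]1(C)O)=C\C=C\C=C(C)\C=C\C=C(C)\C=C\[C@H]1C(C)(C)CC(=O)C[C@@]1(C)O | target

**Step count and risks**

Total step count: 19. Longest linear sequence: 13 steps (1, 2, 3, 9–16, 18, 19).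

Steps most likely to fail:

Step 3. In the aldol phase the C5 methyl ketone may be enolised instead of the C3 one, the facial selectivity at C5 may be low, or the ketol may lose water under the amine/acid catalyst. A co-formed C5 epimer would be compound 20 and would simply enter step 12. The fallback sets out from 3: the same ozonolysis and acetalisation are followed by pyrrolidine/AcOH at 40 °C, so that the aldol condensation runs to completion and gives enone 18 directly, where C5 is no longer a stereocentre; this comes back to the route at 18 for the (5S,6S) half. For the (5'R,6'S) half the C5–O bond is then made by a tethered conjugate addition instead of the aldol. Hydrolysis of the acetal of 18 (aq. oxalic acid, THF) should give 2-[(1S)-2,6,6-trimethyl-4-oxocyclohex-2-en-1-yl]acetaldehyde F1. K2CO3 in MeOH forms the methyl hemiacetal, whose alkoxide adds 5-exo to C5 from the face of the tether and should give the cis-fused (3aS,7aR)-2-methoxy-4,4,7a-trimethylhexahydro-1-benzofuran-6(2H)-one F2. Ketalisation under the conditions of step 4 gives (3aS,7aR)-2,6,6-trimethoxy-4,4,7a-trimethyloctahydro-1-benzofuran F3. Et3SiOTf/2,6-lutidine followed by water should open the mixed acetal and silylate the freed tertiary alkoxide, which comes back to the route at 10.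

Step 6 (and its twin, step 14). The strong base at 90 °C may degrade the iodoenoate 11 or divert the hydrazone into a Bamford–Stevens elimination, and reversible re-addition of the palladium hydride may scramble the alkene geometry. The fallback sets out from 10: one-pot enol nonaflate formation and elimination (C4F9SO2F, phosphazene base, THF) should give the terminal alkyne triethyl{[2-ethynyl-5,5-dimethoxy-1,3,3-trimethylcyclohexyl]oxy}silane F6 (ring stereocentres as in 10). Syn-hydroboration with pinacolborane catalysed by Cp2Zr(H)Cl gives the (E)-alkenyl pinacol boronate F7. Suzuki coupling of this boronate with 11 (Pd(PPh3)4, aq. K3PO4, THF) forms the C8–C9 bond with a fixed (7E) geometry and comes back to the route at 13; the same sequence from 22 would reach 24.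

Step 1. The photoproduct can revert photochemically to an achiral dienyl ketene that recloses to either enantiomer, so enantiomeric purity may be eroded, and over-irradiation lowers the yield. The fallback sets out from 2 of eroded purity: NaBH4 reduction gives (1R,5S)-2,7,7-trimethylbicyclo[3.1.1]hept-2-en-6-ol (chrysanthenol) F4, which is resolved by lipase-catalysed acylation with vinyl acetate. The required series is collected either as unreacted alcohol or as (1R,5S)-2,7,7-trimethylbicyclo[3.1.1]hept-2-en-6-yl acetate F5, which is methanolysed (K2CO3, MeOH). Oxidation with Dess–Martin periodinane comes back to the route at enantiomerically enriched 2.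

Further compounds
F1 | step 3 | 2-[(1S)-2,6,6-trimethyl-4-oxocyclohex-2-en-1-yl]acetaldehyde | O=CC[C@H]1C(C)(C)CC(=O)C=C1C
F2 | step 3 | (3aS,7aR)-2-methoxy-4,4,7a-trimethylhexahydro-1-benzofuran-6(2H)-one | COC1C[C@H]2C(C)(C)CC(=O)C[C@@]2(C)O1
F3 | step 3 | (3aS,7aR)-2,6,6-trimethoxy-4,4,7a-trimethyloctahydro-1-benzofuran | COC1C[C@H]2C(C)(C)CC(OC)(OC)C[C@@]2(C)O1
F4 | step 1 | (1R,5S)-2,7,7-trimethylbicyclo[3.1.1]hept-2-en-6-ol (chrysanthenol) | CC1=CC[C@@H]2C(O)[C@H]1C2(C)C
F5 | step 1 | (1R,5S)-2,7,7-trimethylbicyclo[3.1.1]hept-2-en-6-yl acetate | CC1=CC[C@@H]2C(OC(C)=O)[C@H]1C2(C)C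
F6 | step 6 | triethyl{[2-ethynyl-5,5-dimethoxy-1,3,3-trimethylcyclohexyl]oxy}silane (ring stereocentres as in 10) | C#C[C@H]1C(C)(C)CC(OC)(OC)C[C@@]1(C)O[Si](CC)(CC)CC
F7 | step 6 | (E)-alkenyl pinacol boronate from F6 | CC1(C)OB(/C=C/[C@H]2C(C)(C)CC(OC)(OC)C[C@@]2(C)O[Si](CC)(CC)CC)OC1(C)C
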